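## The problem

The target, 2-(2,6-dimethoxy-4-propylphenoxy)-4-(3-hydroxypropyl)-6-methoxyphenol 12, is a diaryl ether in which ring A is a 2,6-dimethoxy-4-propylphenyl unit and ring B is a phenol carrying the aryloxy group on C1, the free hydroxyl on C2, a methoxy group on C3 and a 3-hydroxypropyl chain on C5. The ether oxygen is flanked by three ortho substituents, the two methoxy groups of ring A and the hydroxyl of ring B, so the aryl–oxygen bond has to be made by a reaction that accepts a hindered, electron-rich phenoxide. Of the five oxygens bound to the rings only the one on C2 of ring B is free, and its identity should be fixed by construction and not by a selective demethylation. The molecule has no stereocentre, so every selectivity question is one of site and no centre is available or needed to control another. The free 2,6-dioxygenated phenol is easily oxidised towards quinones, the aryl methyl ethers rule out strong Lewis acids, and the primary alcohol is best introduced last. The feature that opens the way is that the three-carbon chain on C5 of ring B lies para to the C2 hydroxyl while both carbons ortho to that hydroxyl, C1 and C3, are substituted. This is the pattern in which an allyl group on the phenol oxygen migrates thermally to the para carbon.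

## Retrosynthesis

12 from 11. The C–O bond of the primary alcohol is cut, which leads back to the terminal alkene 4-allyl-2-(2,6-dimethoxy-4-propylphenoxy)-6-methoxyphenol 11. An allyl group is what a sigmatropic shift can deliver, whereas an ester or a protected alcohol carried through the sequence would cost extra redox or protecting-group steps. Alkene 11 lacks the primary alcohol, so nothing sensitive on the chain has to pass through the hot step. The forward reaction must hydrate the alkene at its terminal carbon in the presence of a free phenol.

11 from 7. The C5–CH2 bond of ring B is cut, which gives the allyl ether 2-(allyloxy)-1-(2,6-dimethoxy-4-propylphenoxy)-3-methoxybenzene 7. The neighbouring cuts are weaker: a cross-coupling needs a halogen placed para to the hydroxyl next to the activated ring A, and a Friedel–Crafts allylation risks attack on ring A and polyallylation. The sigmatropic cut uses the C2 oxygen, which must end up free anyway, as the site from which the chain is delivered. Ether 7 has no carbon substituent on ring B at all. The forward reaction is a thermal double [3,3] shift through ortho dienone 8 or 9 and para dienone 10; it must deliver the allyl group only to C5 and leave the diaryl ether intact.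

7 from 5 and 6. The O–allyl bond is cut, which gives 2-(2,6-dimethoxy-4-propylphenoxy)-6-methoxyphenol 5 and allyl bromide 6. The forward reaction is the O-alkylation of a 2,6-disubstituted phenoxide by an unhindered allylic halide.

5 from 3. The C2 hydroxyl is traced back to a formyl group in 2-(2,6-dimethoxy-4-propylphenoxy)-6-methoxybenzaldehyde 3, by way of aryl formate 4. The formyl group serves twice: it activates the neighbouring carbon for the ether-forming substitution and is then turned into the one free hydroxyl. Which oxygen of ring B stays unmethylated is thus decided without any selective deprotection. The forward reaction needs migration of the aryl group and not of hydrogen in a peracid oxidation, which two ortho oxygen substituents favour.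

3 from 1 and 2. The diaryl ether is cut at the C1–O bond of ring B, which gives 2,6-dimethoxy-4-propylphenol 1 and 2-fluoro-6-methoxybenzaldehyde 2. Ring A is electron-rich and cannot act as the electrophile, but as phenol 1 it arrives with both methoxy groups and the propyl chain in place. Ring B as aldehyde 2 carries fluorine ortho to the formyl group. A metal-catalysed coupling of two hindered, electron-rich partners is less reliable than this addition–elimination. The forward reaction is the addition of a hindered phenoxide to an ortho-fluorobenzaldehyde.

## Roads not taken

Alternative 1: Ring A is built last, by cutting its C4–C5 and C6–C1 bonds.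
- **Forward key step.** With NaOMe, dimethyl malonate A4 adds to the β-carbon of the aryloxymethyl enone A2. The aryloxy-bearing α-carbon then attacks one ester group of the malonate A4, closing ring A as the 1,3-dione A1.
- **Merits.** The ether oxygen is joined to the future ring A by simple alkylation of the ring B phenol A3, so no hindered aryl–oxygen bond formation is needed; in this respect the road is better than the chosen plan. The annulation also places the propyl group and the 1,3-dioxygenation correctly.
- **Weak points.** The dione A1 is far from 12. It still needs ester removal with decarboxylation, dehydrogenation of the cyclohexanedione to a resorcinol beside the electron-rich ring B, double O-methylation, ester reduction and debenzylation. The phenol A3 and the enone A2 each take several steps to make, including the differentiation of three adjacent oxygens on ring B.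
- **Comparison.** The chosen plan answers the hindered-ether problem with one substitution on an activated fluoroarene, takes ring A complete and aromatic, and is five steps long.

Alternative 2: Ring B is assembled by cutting its C1–C6 and C3–C4 bonds.
- **Forward key step.** With t-BuOK, the two α-methylenes of ketone A6 condense with the two termini of the 2-substituted vinamidinium salt A7. Both dimethylamino groups are expelled and phenol A5 forms directly; hydrogenolysis of its benzyl ether would then give 12.
- **Merits.** The road is convergent. Connectivity alone fixes the substitution pattern of ring B, free hydroxyl included. The diaryl ether oxygen is again attached by alkylation of phenol 1 and not by arylation. In convergence and in avoiding the hindered substitution it is as good as or better than the chosen plan, and its step count is comparable.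
- **Weak points.** This benzannulation is established mainly for ketones with well-activated α-positions, and a ketone such as A6, whose two α-carbons bear an alkoxy and an aryloxy group, is a less certain partner. The salt A7 has to come from a Vilsmeier-type formylation of the corresponding substituted acetic acid, which works less well for alkyl- than for aryl-substituted acids.
- **Comparison.** The chosen plan rests on reaction types with close analogy on the same substrate class, needs no protecting group and starts from three purchasable building blocks.

Alternative 3: The O–C1 bond of ring A is cut with ring A at the cyclohexane-1,3-dione oxidation level.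
- **Forward key step.** Rh2(OAc)4 decomposes the diazo dione A9, and the carbenoid inserts into the single free O–H of the ring B phenol A3 to give the aryloxy dione A8.
- **Merits.** The bond forms under neutral, mild conditions that are largely insensitive to ortho substitution. In the mildness of the ether-forming event this road is superior to the chosen plan.
- **Weak points.** The dione A8 must still be aromatised, bis-methylated, reduced at the ester and debenzylated. The dehydrogenation has to be selective beside an electron-rich ring and benzylic positions. The phenol A3 needs a multi-step preparation. The carbenoid could also attack the arene or the benzyl ether oxygen.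
- **Comparison.** The chosen plan uses an already aromatic ring A, makes no redox adjustment on the side chain beyond the final hydration and is roughly half as long.

Key step: step 4

## Route

Remark: ring B is numbered C1 (aryloxy), C2 (hydroxyl), C3 (methoxy), C5 (side chain). Compounds 1, 2 and 6 are taken as purchasable; should 1 have to be made, hydrogenation of 4-allyl-2,6-dimethoxyphenol would supply it.

Step 1
Reactants: 1 2,6-dimethoxy-4-propylphenol; 2 2-fluoro-6-methoxybenzaldehyde
Product: 3 2-(2,6-dimethoxy-4-propylphenoxy)-6-methoxybenzaldehyde
Conditions: Cs2CO3, DMSO, 100 °C
Reagents that add atoms: none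
Why: Nucleophilic aromatic substitution by addition–elimination: the phenoxide of 1 adds to the fluorine-bearing carbon of 2, the ortho formyl group stabilises the Meisenheimer intermediate, and fluoride leaves. Cs2CO3 in DMSO gives a poorly solvated phenoxide that offsets the two flanking methoxy groups, and 2 has no enolisable hydrogen, so the aldehyde should tolerate the base.

Step 2
Reactants: 3 2-(2,6-dimethoxy-4-propylphenoxy)-6-methoxybenzaldehyde
Product: 5 2-(2,6-dimethoxy-4-propylphenoxy)-6-methoxyphenol, via aryl formate 4 (not isolated)
Conditions: mCPBA, CH2Cl2, 0 °C to rt; aq Na2S2O3/NaHCO3 wash; then K2CO3 (0.2 equiv), MeOH, rt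
Reagents that add atoms: mCPBA (3-chloroperoxybenzoic acid), O=C(OO)c1cccc(Cl)c1
Why: Dakin-type Baeyer–Villiger oxidation: the peracid adds to the aldehyde and the electron-rich aryl group, with oxygen on both ortho carbons, migrates in preference to hydrogen to give formate 4. Base-catalysed methanolysis of the crude formate then releases phenol 5; the ether linkages and the propyl chain are inert.

Step 3
Reactants: 5 2-(2,6-dimethoxy-4-propylphenoxy)-6-methoxyphenol; 6 allyl bromide (3-bromoprop-1-ene)
Product: 7 2-(allyloxy)-1-(2,6-dimethoxy-4-propylphenoxy)-3-methoxybenzene
Conditions: K2CO3, acetone, reflux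
Reagents that add atoms: none
Why: Williamson ether synthesis: the 2,6-disubstituted phenoxide is alkylated on oxygen by an unhindered, activated primary allylic bromide. Both ortho carbons are blocked, so C-allylation at this stage is not expected.

Step 4
Reactants: 7 2-(allyloxy)-1-(2,6-dimethoxy-4-propylphenoxy)-3-methoxybenzene
Product: 11 4-allyl-2-(2,6-dimethoxy-4-propylphenoxy)-6-methoxyphenol, via methoxy-side ortho dienone 8 (not isolated), via aryloxy-side ortho dienone 9 (not isolated), via para dienone 10 (not isolated)
Conditions: PhNEt2 (degassed), 200 °C, sealed tube, Ar
Reagents that add atoms: none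
Why: Aromatic para-Claisen rearrangement: a [3,3] shift of the allyl aryl ether breaks the O–CH2 bond and joins the allyl terminus to an ortho carbon of ring B, either C3 (dienone 8) or C1 (dienone 9). Neither dienone has a hydrogen on its sp3 ring carbon, so it cannot tautomerise to an ortho-allylphenol, and a Cope [3,3] shift carries the allyl group on to C5, forming the C5–CH2 bond in dienone 10. Enolisation of 10 restores the aromatic ring and gives phenol 11; the allyl group is inverted twice and is unsubstituted, so a single constitutional isomer should result. The closest known case is the thermal rearrangement of allyl 2,6-dimethoxyphenyl ether to 4-allyl-2,6-dimethoxyphenol, from which 7 differs only in having an aryloxy group in place of one methoxy group. No ring is closed and no stereocentre is kept, since the sp3 centres of 8, 9 and 10 vanish on aromatisation. The step needs site selectivity for C5, and the oxygen substituents on C1 and C3 secure it: whichever ortho carbon is attacked first, the dienone is non-enolisable and both paths converge on 10. Ring A carries no allyloxy group and cannot take part in a concerted shift, and the diaryl ether and methyl ethers should be stable at 200 °C. Degassed N,N-diethylaniline is a basic, high-boiling medium that suppresses acid-catalysed ether cleavage and keeps air from the phenol formed.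

Step 5
Reactants: 11 4-allyl-2-(2,6-dimethoxy-4-propylphenoxy)-6-methoxyphenol
Product: 12 2-(2,6-dimethoxy-4-propylphenoxy)-4-(3-hydroxypropyl)-6-methoxyphenol
Conditions: 9-BBN (3 equiv), THF, 0 °C to rt; then aq NaOH, 30% H2O2, 0 °C to rt
Reagents that add atoms: hydrogen peroxide, OO
Why: Hydroboration–oxidation: 9-BBN places boron on the terminal carbon of the allyl group (anti-Markovnikov, steric control) and alkaline H2O2 replaces boron by hydroxyl. One equivalent of the borane is consumed by the phenol O–H, hence the excess, and the resulting O-borinate is hydrolysed in the work-up; no stereocentre is created.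

## Compound list

1 | 2,6-dimethoxy-4-propylphenol | CCCc1cc(OC)c(O)c(OC)c1 | starting material
2 | 2-fluoro-6-methoxybenzaldehyde | COc1cccc(F)c1C=O | starting material
3 | 2-(2,6-dimethoxy-4-propylphenoxy)-6-methoxybenzaldehyde | CCCc1cc(OC)c(Oc2cccc(OC)c2C=O)c(OC)c1 | intermediate
4 | 2-(2,6-dimethoxy-4-propylphenoxy)-6-methoxyphenyl formate | CCCc1cc(OC)c(Oc2cccc(OC)c2OC=O)c(OC)c1 | intermediate (not isolated)
5 | 2-(2,6-dimethoxy-4-propylphenoxy)-6-methoxyphenol | CCCc1cc(OC)c(Oc2cccc(OC)c2O)c(OC)c1 | intermediate
6 | allyl bromide (3-bromoprop-1-ene) | C=CCBr | starting material
7 | 2-(allyloxy)-1-(2,6-dimethoxy-4-propylphenoxy)-3-methoxybenzene | CCCc1cc(OC)c(Oc2cccc(OC)c2OCC=C)c(OC)c1 | intermediate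
8 | 6-allyl-2-(2,6-dimethoxy-4-propylphenoxy)-6-methoxycyclohexa-2,4-dien-1-one (racemic, transient) | C=CCC1(OC)C=CC=C(Oc2c(OC)cc(CCC)cc2OC)C1=O | intermediate (not isolated)
9 | 6-allyl-6-(2,6-dimethoxy-4-propylphenoxy)-2-methoxycyclohexa-2,4-dien-1-one (racemic, transient) | C=CCC1(Oc2c(OC)cc(CCC)cc2OC)C=CC=C(OC)C1=O | intermediate (not isolated)
10 | 4-allyl-2-(2,6-dimethoxy-4-propylphenoxy)-6-methoxycyclohexa-2,5-dien-1-one (racemic, transient) | C=CCC1C=C(OC)C(=O)C(Oc2c(OC)cc(CCC)cc2OC)=C1 | intermediate (not isolated)
11 | 4-allyl-2-(2,6-dimethoxy-4-propylphenoxy)-6-methoxyphenol | CCCc1cc(OC)c(Oc2cc(CC=C)cc(OC)c2O)c(OC)c1 | intermediate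
12 | 2-(2,6-dimethoxy-4-propylphenoxy)-4-(3-hydroxypropyl)-6-methoxyphenol | CCCc1cc(OC)c(Oc2cc(CCCO)cc(OC)c2O)c(OC)c1 | target

## Step count and risk

Total step count: 5. Longest linear sequence: 5 steps (1 to 3 to 5 to 7 to 11 to 12).

**Step 4 (key step).** At about 200 °C, cleavage of the allyl–oxygen bond may compete with the concerted shifts, because both ortho dienones are crowded, fully substituted α-oxygenated ketones. This would show up as loss of the allyl group and intermolecular allyl transfer. The dienones could also be diverted by reversible intramolecular cycloaddition with the pendant alkene. The fallback sets out from 5 and returns at 11. Para-bromination of the free phenol (NBS, MeCN, 0 °C) should give 4-bromo-2-(2,6-dimethoxy-4-propylphenoxy)-6-methoxyphenol F1, since the position para to the free hydroxyl is the most activated site of either ring. A neutral Stille coupling of this bromide with allyltributylstannane (Pd(PPh3)4, DMF, 100 °C) would then install the allyl group at C5 and give 11.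

**Step 1.** The addition of the doubly ortho-substituted phenoxide may be slow, because the formyl activator of 2 is weakened by donation from its ortho methoxy group, and prolonged heating in base could then degrade the aldehyde. The fallback sets out from 1 and returns at 3. Addition–elimination is replaced by a copper-catalysed Ullmann ether coupling of 1 with purchasable 2-bromo-6-methoxybenzaldehyde (CuI, picolinic acid, K3PO4, DMSO, 90 °C), in which the carbon–bromine bond is activated at copper with help from the neighbouring formyl oxygen. This fallback makes no compound outside the route, hence the entry F0. The fallback under step 2 also bypasses this step.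

**Step 2.** Hydrogen may migrate in place of the aryl group, which would lead to the carboxylic acid, and the peracid may also oxidise the electron-rich diaryl ether or the liberated phenol. The fallback sets out from 1 and returns at 5; it introduces the oxygen through nitrogen and uses no peroxide. Nucleophilic aromatic substitution of 1 on 1-fluoro-3-methoxy-2-nitrobenzene (K2CO3, DMF, 80 °C), where the nitro group activates far more strongly than formyl, should give 1,3-dimethoxy-2-(3-methoxy-2-nitrophenoxy)-5-propylbenzene F2. Hydrogenation (H2, Pd/C, EtOAc) would give 2-(2,6-dimethoxy-4-propylphenoxy)-6-methoxyaniline F3. Diazotisation (NaNO2, aq H2SO4/THF, 0 °C) would give 2-(2,6-dimethoxy-4-propylphenoxy)-6-methoxybenzenediazonium hydrogensulfate F4, used without isolation. Copper-mediated hydroxylation (Cu2O, excess Cu(NO3)2, H2O, rt) would then give 5; both positions of ring A ortho to the ether oxygen are blocked, which disfavours radical cyclisation onto that ring.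

**Step 5.** The electron-rich phenolate may be degraded oxidatively during the alkaline peroxide work-up, and conversion may be incomplete because the phenol O–H consumes borane. The fallback sets out from 11 and returns at 12. Silylation (TBSCl, imidazole, DMF, rt) should give tert-butyl[4-allyl-2-(2,6-dimethoxy-4-propylphenoxy)-6-methoxyphenoxy]dimethylsilane F5. Hydroboration with 9-BBN in THF and oxidation with NaBO3·4H2O in water at rt would give 3-[4-(tert-butyldimethylsilyloxy)-3-(2,6-dimethoxy-4-propylphenoxy)-5-methoxyphenyl]propan-1-ol F6. Desilylation (TBAF, THF, 0 °C) would release 12, so the phenol is never exposed as its anion to peroxide.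

## Further compounds

F1 | step 4 | 4-bromo-2-(2,6-dimethoxy-4-propylphenoxy)-6-methoxyphenol | CCCc1cc(OC)c(Oc2cc(Br)cc(OC)c2O)c(OC)c1
F0 | step 1 | none | none
F2 | step 2 | 1,3-dimethoxy-2-(3-methoxy-2-nitrophenoxy)-5-propylbenzene | CCCc1cc(OC)c(Oc2cccc(OC)c2[N+](=O)[O-])c(OC)c1
F3 | step 2 | 2-(2,6-dimethoxy-4-propylphenoxy)-6-methoxyaniline | CCCc1cc(OC)c(Oc2cccc(OC)c2N)c(OC)c1
F4 | step 2 | 2-(2,6-dimethoxy-4-propylphenoxy)-6-methoxybenzenediazonium hydrogensulfate | CCCc1cc(OC)c(Oc2cccc(OC)c2[N+]#N)c(OC)c1.OS(=O)(=O)[O-]
F5 | step 5 | tert-butyl[4-allyl-2-(2,6-dimethoxy-4-propylphenoxy)-6-methoxyphenoxy]dimethylsilane | CCCc1cc(OC)c(Oc2cc(CC=C)cc(OC)c2O[Si](C)(C)C(C)(C)C)c(OC)c1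
F6 | step 5 | 3-[4-(tert-butyldimethylsilyloxy)-3-(2,6-dimethoxy-4-propylphenoxy)-5-methoxyphenyl]propan-1-ol | CCCc1cc(OC)c(Oc2cc(CCCO)cc(OC)c2O[Si](C)(C)C(C)(C)C)c(OC)c1
A1 | alternative 1 | methyl 3-[2-(benzyloxy)-3-methoxy-5-(3-methoxy-3-oxopropyl)phenoxy]-2,4-dioxo-6-propylcyclohexane-1-carboxylate (mixture of labile epimers and enols) | CCCC1CC(=O)C(Oc2cc(CCC(=O)OC)cc(OC)c2OCc2ccccc2)C(=O)C1C(=O)OC
A2 | alternative 1 | methyl 3-[4-(benzyloxy)-3-methoxy-5-{[(3E)-2-oxohept-3-en-1-yl]oxy}phenyl]propanoate | CCC/C=C/C(=O)COc1cc(CCC(=O)OC)cc(OC)c1OCc1ccccc1
A3 | alternative 1 | methyl 3-[4-(benzyloxy)-3-hydroxy-5-methoxyphenyl]propanoate | COC(=O)CCc1cc(O)c(OCc2ccccc2)c(OC)c1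
A4 | alternative 1 | dimethyl malonate | COC(=O)CC(=O)OC
A5 | alternative 2 | 4-[3-(benzyloxy)propyl]-2-(2,6-dimethoxy-4-propylphenoxy)-6-methoxyphenol | CCCc1cc(OC)c(Oc2cc(CCCOCc3ccccc3)cc(OC)c2O)c(OC)c1
A6 | alternative 2 | 1-(2,6-dimethoxy-4-propylphenoxy)-3-methoxypropan-2-one | CCCc1cc(OC)c(OCC(=O)COC)c(OC)c1
A7 | alternative 2 | 2-[3-(benzyloxy)propyl]-1,3-bis(dimethylamino)trimethinium hexafluorophosphate | CN(C)C=C(CCCOCc1ccccc1)C=[N+](C)C.F[P-](F)(F)(F)(F)F
A8 | alternative 3 | methyl 3-{4-(benzyloxy)-3-[(2,6-dioxo-4-propylcyclohexyl)oxy]-5-methoxyphenyl}propanoate (enolisable, no fixed configuration) | CCCC1CC(=O)C(Oc2cc(CCC(=O)OC)cc(OC)c2OCc2ccccc2)C(=O)C1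
A9 | alternative 3 | 2-diazo-5-propylcyclohexane-1,3-dione | CCCC1CC(=O)C(=[N+]=[N-])C(=O)C1
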